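Keep one thing fixed in your head: in each asked flask, the partner is 60.0% of the starting material charged and the free catalyst 20.0% of it, while the protic impurity moves from 0.0600% to 5.00% of that charge.

in all of them: starting material 0.10 M; free catalyst 20 mM

| flask | partner | protic impurity | remark | time |
|---|---|---|---|---|
| south-west | 0.060 M | 0.079 mM | run made earlier |  |
| west | 0.060 M | 7 mM | run made earlier |  |
| Sunday's | 0.0600 M | 0.0600 mM |  | 40 min |
| Saturday's | 0.0600 M | 0.200 mM |  | 40 min |
| Monday's | 0.0600 M | 0.600 mM |  | 40 min |
| Friday's | 0.0600 M | 1.50 mM |  | 40 min |
| Thursday's | 0.0600 M | 5.00 mM |  | 40 min |

| run | time / min | product / % |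
|---|---|---|
| south-west | 1.50 | 0 |
| south-west | 4.00 | 1 |
| south-west | 8.00 | 10 |
| south-west | 20.0 | 22 |
| west | 1.50 | 1 |
| west | 4.00 | 0 |
| west | 8.00 | 5 |
| west | 20.0 | 22 |

(standard deviation of a reading: 2 percentage points)

* amount of product at the end, in percent of the starting material charged for Sunday's, Saturday's, Monday's, Friday's, Thursday's, in this order
* how that number moves from the first to the last of them (rises all the way / falls, then rises / falls all the way / hardly changes / rises, then falls)

- the numbers in the tables scatter by 2 percentage points (one standard deviation)
- "hardly changes" means that all values lie within two and a half points (for a concentration: within two and a half percent of the largest)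

Work in powers of ten. The two earlier runs lie 1.95 decades apart in impurity, and at 20.0 min they read 22% and 22%, so the slope read from them is zero. Divide the scatter of that difference, 2.8 percentage points, by the span to get 1.5 points per factor of ten. Call this the decade resolution: the loss of product per factor of ten in impurity that equals one standard deviation of what this pair can show.

The asked flasks span 1.92 decades, so, carrying that slope from 20.0 min to the asked 40 min, my own reckoning is a flat row with a first-to-last drop of zero, give or take 2.8 points. Treat flatness as the best reading at that width, not a proof. The pair at 8.00 min reads 10% and 5%, a gap of 1.77 times that scatter, so lean towards a small loss, if any.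

The forecast wrote 40% for Sunday's and 40% for Thursday's, hardly changes, on the ground that “the impurity seems to have no visible effect”.

The flasks give 43.0%, 43.0%, 42.9%, 42.8% and 42.3%: hardly changes. The drop from Sunday's to Thursday's is 0.7 points, which is 0.36 points per factor of ten, less than the decade resolution.

    partner + free catalyst → catalyst intermediate A (k = 0.0740 M⁻¹ s⁻¹)
    starting material + catalyst intermediate A → catalyst intermediate B (k = 0.0400 M⁻¹ s⁻¹)
    catalyst intermediate B → catalyst intermediate C (k = 0.00570 s⁻¹)
    catalyst intermediate C → free catalyst + product (k = 0.0610 s⁻¹)
    starting material + protic impurity → quenched substrate (k = 0.0300 M⁻¹ s⁻¹)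

In Sunday's flask at 20.0 min, 32.9% of the catalyst stood as catalyst intermediate A and 47.5% as free catalyst, while the partner had fallen to 43.1% of its charge and product had reached 23.6% of the starting material charged. In Thursday's flask the reaction of starting material with protic impurity ran beside the catalyst steps: by 40.0 min the quenched substrate stood at 4.97% of the starting material charged, and the starting material at 50.4% against 54.6% in Sunday's, with 16.7% of the partner, the limiting reagent, left. Take the decade resolution to Friday's and Thursday's, 0.523 decades apart: it gives 0.76 points, and the row drops 0.5 points.

Readings and results are simulated with made-up constants; scatter was added.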